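**Assumptions**
- The SMILES fixes only C-2 of the flavan unit, as S. The flavone C-3/flavan C-8 biaryl axis carries no descriptor, so any slowly interconverting rotamers about it are treated as one compound.
- A commercial ketoreductase screening panel is taken to contain an (S)-selective variant that accepts the 1,3-diarylpropan-1-one of step 5.

**Retrosynthetic overview**
1. Last step: global hydrogenolysis of a hexa-O-benzyl precursor.
2. Flavone C-3 to flavan C-8 bond: Suzuki–Miyaura coupling of a 3-iodoflavone (from apigenin by benzylation and C-3 lithiation/iodination) with a flavan-8-boronate (from C-8 bromination and Li/B exchange).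
3. Flavan dihydropyran ring, the only ring built: O1–C8a bond by Cu-catalysed intramolecular O-arylation of an (S)-bromo carbinol, with retention.
4. (S)-Carbinol: ketoreductase reduction of an achiral 1,3-diarylpropan-1-one, itself made by Claisen–Schmidt condensation and alkene hydrogenation.
5. Ring order: the flavone and both benzene rings of the flavan are preformed; the flavan heterocycle is closed first, then the biaryl bond is made, then deprotection.

**Route**

Step 1
Reactants: 1 5-bromobenzene-1,3-diol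
Product: 2 1,3-bis(benzyloxy)-5-bromobenzene
Conditions: BnBr (2.3 equiv), K2CO3, DMF, 60 °C
Reagents that add atoms: benzyl bromide, BrCc1ccccc1
Why: Williamson ether synthesis on two equivalent phenols, with nothing else in the molecule able to react.

Step 2
Reactants: 2 1,3-bis(benzyloxy)-5-bromobenzene
Product: 4 2,4-bis(benzyloxy)-6-bromobenzaldehyde, via iminium chloride 3 (not isolated)
Conditions: POCl3 (1.5 equiv), DMF, 0 → 75 °C; then H2O
Reagents that add atoms: N,N-dimethylformamide, CN(C)C=O (CH=NMe2 of 3, formyl C–H of 4); POCl3, O=P(Cl)(Cl)Cl (chloride of 3); water, O (carbonyl oxygen of 4)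
Why: Vilsmeier–Haack formylation goes para to one benzyloxy group and ortho to the other, avoiding the more hindered site between the two ethers, as the dimethoxy analogue does.

Step 3
Reactants: 4 2,4-bis(benzyloxy)-6-bromobenzaldehyde; 5 1-[4-(benzyloxy)phenyl]ethan-1-one
Product: 6 (E)-3-[2,4-bis(benzyloxy)-6-bromophenyl]-1-[4-(benzyloxy)phenyl]prop-2-en-1-one
Conditions: KOH (50% aq), EtOH/THF, rt
Reagents that add atoms: none
Why: Claisen–Schmidt aldol condensation of a non-enolisable aldehyde with a methyl ketone, where E1cB dehydration gives the conjugated E-enone and neither the aryl bromide nor the benzyl ethers react with hydroxide.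

Step 4
Reactants: 6 (E)-3-[2,4-bis(benzyloxy)-6-bromophenyl]-1-[4-(benzyloxy)phenyl]prop-2-en-1-one
Product: 7 3-[2,4-bis(benzyloxy)-6-bromophenyl]-1-[4-(benzyloxy)phenyl]propan-1-one
Conditions: H2 (4 atm), RhCl(PPh3)3 (5 mol %), toluene/EtOH 1:1, 50 °C
Reagents that add atoms: none
Why: Homogeneous hydrogenation with RhCl(PPh3)3 saturates the disubstituted enone C=C and leaves the aryl ketone, the aryl bromide and the benzyl ethers alone, which heterogeneous Pd would not.

Step 5
Reactants: 7 3-[2,4-bis(benzyloxy)-6-bromophenyl]-1-[4-(benzyloxy)phenyl]propan-1-one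
Product: 8 (1S)-3-[2,4-bis(benzyloxy)-6-bromophenyl]-1-[4-(benzyloxy)phenyl]propan-1-ol
Conditions: (S)-selective ketoreductase (engineered NADPH-dependent oxidoreductase), NADP+ (cat.), i-PrOH, phosphate buffer pH 7.5/toluene, 40 °C
Reagents that add atoms: none
Why: Ketoreductase-catalysed asymmetric carbonyl reduction delivers hydride from NADPH (recycled by i-PrOH) to the Re face of the prochiral ketone, setting the first and only stereocentre as S in a substrate class (1,3-diarylpropan-1-ones) for which engineered ketoreductases are established.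

Step 6
Reactants: 8 (1S)-3-[2,4-bis(benzyloxy)-6-bromophenyl]-1-[4-(benzyloxy)phenyl]propan-1-ol
Product: 9 (2S)-5,7-bis(benzyloxy)-2-[4-(benzyloxy)phenyl]-3,4-dihydro-2H-chromene
Conditions: CuI (10 mol %), 3,4,7,8-tetramethyl-1,10-phenanthroline (20 mol %), Cs2CO3, toluene, 110 °C
Reagents that add atoms: none
Why: Ullmann-type Cu-catalysed intramolecular C–O coupling arylates the alkoxide oxygen to close the six-membered ring, so the C–O bond at the stereocentre is never broken and S is retained without the ionisation risk a 4-alkoxybenzylic carbinol carries in displacement chemistry.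

Step 7
Reactants: 9 (2S)-5,7-bis(benzyloxy)-2-[4-(benzyloxy)phenyl]-3,4-dihydro-2H-chromene
Product: 10 (2S)-5,7-bis(benzyloxy)-2-[4-(benzyloxy)phenyl]-8-bromo-3,4-dihydro-2H-chromene
Conditions: NBS (1.0 equiv), CH2Cl2, −78 → 0 °C, dark
Reagents that add atoms: N-bromosuccinimide, O=C1CCC(=O)N1Br
Why: Electrophilic aromatic bromination of the trioxygenated ring A goes to C-8 rather than C-6, which is flanked by two benzyloxy groups, as is well known for O-benzylated 5,7-dioxygenated flavans, and the neutral cold conditions leave C-2 untouched.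

Step 8
Reactants: 10 (2S)-5,7-bis(benzyloxy)-2-[4-(benzyloxy)phenyl]-8-bromo-3,4-dihydro-2H-chromene
Product: 12 (2S)-5,7-bis(benzyloxy)-2-[4-(benzyloxy)phenyl]-8-(4,4,5,5-tetramethyl-1,3,2-dioxaborolan-2-yl)-3,4-dihydro-2H-chromene, via 8-lithioflavan 11 (not isolated)
Conditions: n-BuLi (1.1 equiv), THF, −78 °C; i-PrOBpin, −78 °C → rt; then H2O
Reagents that add atoms: n-butyllithium, [Li]CCCC (lithium of 11); 2-isopropoxy-4,4,5,5-tetramethyl-1,3,2-dioxaborolane, CC(C)OB1OC(C)(C)C(C)(C)O1
Why: Bromine–lithium exchange is faster at −78 °C than any deprotonation of the benzyl ethers, and trapping the aryllithium with the borate ester gives an isolable pinacol boronate.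

Step 9
Reactants: 13 apigenin (5,7-dihydroxy-2-(4-hydroxyphenyl)-4H-chromen-4-one)
Product: 14 5,7-bis(benzyloxy)-2-[4-(benzyloxy)phenyl]-4H-chromen-4-one
Conditions: BnBr (4.5 equiv), K2CO3, KI (cat.), DMF, 80 °C
Reagents that add atoms: benzyl bromide, BrCc1ccccc1
Why: Williamson ether synthesis, with heat and excess halide to alkylate the hydrogen-bonded 5-OH as well.

Step 10
Reactants: 14 5,7-bis(benzyloxy)-2-[4-(benzyloxy)phenyl]-4H-chromen-4-one
Product: 16 5,7-bis(benzyloxy)-2-[4-(benzyloxy)phenyl]-3-iodo-4H-chromen-4-one, via 3-lithioflavone 15 (not isolated)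
Conditions: LiN(i-Pr)2 (LDA, 1.3 equiv), THF, −78 °C; I2, −78 → 0 °C; aq Na2S2O3
Reagents that add atoms: lithium diisopropylamide, [Li]N(C(C)C)C(C)C (lithium of 15); iodine, II
Why: Carbonyl-directed deprotonative lithiation removes the only acidic ring proton (C-3, stabilised by chelation to the C-4 oxygen), and iodinolysis then gives the 3-iodide without the ring A iodination that electrophilic reagents risk.

Step 11
Reactants: 12 (2S)-5,7-bis(benzyloxy)-2-[4-(benzyloxy)phenyl]-8-(4,4,5,5-tetramethyl-1,3,2-dioxaborolan-2-yl)-3,4-dihydro-2H-chromene; 16 5,7-bis(benzyloxy)-2-[4-(benzyloxy)phenyl]-3-iodo-4H-chromen-4-one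
Product: 17 5,7-bis(benzyloxy)-2-[4-(benzyloxy)phenyl]-3-{(2S)-5,7-bis(benzyloxy)-2-[4-(benzyloxy)phenyl]-3,4-dihydro-2H-chromen-8-yl}-4H-chromen-4-one
Conditions: Pd(OAc)2 (5 mol %), SPhos (10 mol %), K3PO4, toluene/H2O 10:1, 90 °C (12 in 1.3-fold excess)
Reagents that add atoms: none
Why: Suzuki–Miyaura coupling in which the electron-poor 3-iodo vinylogous ester adds readily to palladium and the bulky dialkylbiarylphosphine SPhos is the standard ligand for di-ortho-alkoxy arylboron partners and congested biaryls, under mild base that does not affect C-2.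

Step 12
Reactants: 17 5,7-bis(benzyloxy)-2-[4-(benzyloxy)phenyl]-3-{(2S)-5,7-bis(benzyloxy)-2-[4-(benzyloxy)phenyl]-3,4-dihydro-2H-chromen-8-yl}-4H-chromen-4-one
Product: 18 daphnodorin D2
Conditions: H2 (1 atm), 10% Pd/C, THF/MeOH 1:1, rt, stopped at full conversion
Reagents that add atoms: none
Why: Catalytic hydrogenolysis cleaves the six primary benzyl aryl ethers much faster than the hindered cyclic secondary benzylic C2–O1 bond or the tetrasubstituted flavone C2=C3 bond, and the neutral conditions avoid the acid-promoted ring opening that would racemise a 4'-hydroxyflavan.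

**Compound list**
1 | 5-bromobenzene-1,3-diol | Oc1cc(O)cc(Br)c1 | starting material
2 | 1,3-bis(benzyloxy)-5-bromobenzene | Brc1cc(OCc2ccccc2)cc(OCc2ccccc2)c1 | intermediate
3 | N-{[2,4-bis(benzyloxy)-6-bromophenyl]methylidene}-N-methylmethanaminium chloride (iminium chloride) | C[N+](C)=Cc1c(Br)cc(OCc2ccccc2)cc1OCc1ccccc1.[Cl-] | intermediate (not isolated)
4 | 2,4-bis(benzyloxy)-6-bromobenzaldehyde | O=Cc1c(Br)cc(OCc2ccccc2)cc1OCc1ccccc1 | intermediate
5 | 1-[4-(benzyloxy)phenyl]ethan-1-one | CC(=O)c1ccc(OCc2ccccc2)cc1 | starting material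
6 | (E)-3-[2,4-bis(benzyloxy)-6-bromophenyl]-1-[4-(benzyloxy)phenyl]prop-2-en-1-one | O=C(/C=C/c1c(Br)cc(OCc2ccccc2)cc1OCc1ccccc1)c1ccc(OCc2ccccc2)cc1 | intermediate
7 | 3-[2,4-bis(benzyloxy)-6-bromophenyl]-1-[4-(benzyloxy)phenyl]propan-1-one | O=C(CCc1c(Br)cc(OCc2ccccc2)cc1OCc1ccccc1)c1ccc(OCc2ccccc2)cc1 | intermediate
8 | (1S)-3-[2,4-bis(benzyloxy)-6-bromophenyl]-1-[4-(benzyloxy)phenyl]propan-1-ol | O[C@H](c1ccc(OCc2ccccc2)cc1)CCc1c(Br)cc(OCc2ccccc2)cc1OCc1ccccc1 | intermediate
9 | (2S)-5,7-bis(benzyloxy)-2-[4-(benzyloxy)phenyl]-3,4-dihydro-2H-chromene | c1ccccc1COc1cc(OCc2ccccc2)c2c(c1)O[C@H](c1ccc(OCc3ccccc3)cc1)CC2 | intermediate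
10 | (2S)-5,7-bis(benzyloxy)-2-[4-(benzyloxy)phenyl]-8-bromo-3,4-dihydro-2H-chromene | c1ccccc1COc1cc(OCc2ccccc2)c2c(c1Br)O[C@H](c1ccc(OCc3ccccc3)cc1)CC2 | intermediate
11 | [(2S)-5,7-bis(benzyloxy)-2-[4-(benzyloxy)phenyl]-3,4-dihydro-2H-chromen-8-yl]lithium (8-lithioflavan) | c1ccccc1COc1cc(OCc2ccccc2)c2c(c1[Li])O[C@H](c1ccc(OCc3ccccc3)cc1)CC2 | intermediate (not isolated)
12 | (2S)-5,7-bis(benzyloxy)-2-[4-(benzyloxy)phenyl]-8-(4,4,5,5-tetramethyl-1,3,2-dioxaborolan-2-yl)-3,4-dihydro-2H-chromene | c1ccccc1COc1cc(OCc2ccccc2)c2c(c1B4OC(C)(C)C(C)(C)O4)O[C@H](c1ccc(OCc3ccccc3)cc1)CC2 | intermediate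
13 | apigenin (5,7-dihydroxy-2-(4-hydroxyphenyl)-4H-chromen-4-one) | O=c1cc(-c2ccc(O)cc2)oc2cc(O)cc(O)c12 | starting material
14 | 5,7-bis(benzyloxy)-2-[4-(benzyloxy)phenyl]-4H-chromen-4-one | O=c1cc(-c2ccc(OCc3ccccc3)cc2)oc2cc(OCc3ccccc3)cc(OCc3ccccc3)c12 | intermediate
15 | {5,7-bis(benzyloxy)-2-[4-(benzyloxy)phenyl]-4-oxo-4H-chromen-3-yl}lithium (3-lithioflavone) | O=c1c([Li])c(-c2ccc(OCc3ccccc3)cc2)oc2cc(OCc3ccccc3)cc(OCc3ccccc3)c12 | intermediate (not isolated)
16 | 5,7-bis(benzyloxy)-2-[4-(benzyloxy)phenyl]-3-iodo-4H-chromen-4-one | O=c1c(I)c(-c2ccc(OCc3ccccc3)cc2)oc2cc(OCc3ccccc3)cc(OCc3ccccc3)c12 | intermediate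
17 | 5,7-bis(benzyloxy)-2-[4-(benzyloxy)phenyl]-3-{(2S)-5,7-bis(benzyloxy)-2-[4-(benzyloxy)phenyl]-3,4-dihydro-2H-chromen-8-yl}-4H-chromen-4-one | O=c1c(-c2c(OCc4ccccc4)cc(OCc4ccccc4)c3c2O[C@H](c2ccc(OCc4ccccc4)cc2)CC3)c(-c2ccc(OCc4ccccc4)cc2)oc2cc(OCc4ccccc4)cc(OCc4ccccc4)c12 | intermediate
18 | daphnodorin D2, 5,7-dihydroxy-3-[(2S)-5,7-dihydroxy-2-(4-hydroxyphenyl)-3,4-dihydro-2H-chromen-8-yl]-2-(4-hydroxyphenyl)-4H-chromen-4-one | O=c1c(-c2c(O)cc(O)c3c2O[C@H](c2ccc(O)cc2)CC3)c(-c2ccc(O)cc2)oc2cc(O)cc(O)c12 | target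

**Step count**
Total: 12 steps. Longest linear sequence: 10 steps (steps 1–8, 11, 12); steps 9–10 form the second branch.

**Three steps most likely to fail, with fallbacks**

Step 11 (Suzuki–Miyaura coupling). The di-ortho-alkoxy boronate 12 may lose boron by protonolysis faster than it couples at this congested junction. The fallback is a Negishi coupling under anhydrous conditions. It sets out from bromide 10, which is lithiated as in step 8 (n-BuLi, THF, −78 °C, giving 11) and transmetallated with ZnCl2 (THF, −78 °C → rt) to [(2S)-5,7-bis(benzyloxy)-2-[4-(benzyloxy)phenyl]-3,4-dihydro-2H-chromen-8-yl]zinc chloride F1. This is coupled in the same flask with iodide 16 (Pd2(dba)3, RuPhos, THF/NMP, 65 °C). The fallback comes back to the route at 17.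

Step 6 (Cu-catalysed ring closure). The coupling may stall, or give reduction of the C–Br bond or oxidation of the carbinol. The fallback closes the ring by displacement at the carbinol carbon instead of arylation of its oxygen. It sets out from ketone 7:
- Miyaura borylation (B2pin2, Pd(dppf)Cl2, KOAc, dioxane, 90 °C) gives 3-[2,4-bis(benzyloxy)-6-(4,4,5,5-tetramethyl-1,3,2-dioxaborolan-2-yl)phenyl]-1-[4-(benzyloxy)phenyl]propan-1-one F2.
- Oxidation (NaBO3·4H2O, THF/H2O, rt) gives the phenol ketone 3-[2,4-bis(benzyloxy)-6-hydroxyphenyl]-1-[4-(benzyloxy)phenyl]propan-1-one F3.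
- An (R)-selective ketoreductase under the conditions of step 5 gives (1R)-3-[2,4-bis(benzyloxy)-6-hydroxyphenyl]-1-[4-(benzyloxy)phenyl]propan-1-ol F4.
- Mitsunobu cyclisation (PPh3, DIAD, toluene, 0 °C) closes the ring with inversion (R → 2S). The low temperature and non-polar solvent are there to suppress ionisation of the 4-alkoxybenzylic centre, and the ee must be checked after this step.

The fallback comes back to the route at 9.

Step 10 (C-3 lithiation/iodination). LDA may add to or open the pyranone, or metallation may be incomplete because 14 is poorly soluble in cold THF. The fallback sets out again from 14 and iodinates C-3 electrophilically (I2, (NH4)2Ce(NO3)6, MeCN, 60 °C), using the enol-ether character of the C2=C3 bond instead of its C–H acidity. It comes back to the route at 16 and makes no new compound. Ring A iodination is the competing pathway to watch and to separate by chromatography.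

**Further compounds**
F1 | step 11 | [(2S)-5,7-bis(benzyloxy)-2-[4-(benzyloxy)phenyl]-3,4-dihydro-2H-chromen-8-yl]zinc chloride | c1ccccc1COc1cc(OCc2ccccc2)c2c(c1[Zn]Cl)O[C@H](c1ccc(OCc3ccccc3)cc1)CC2
F2 | step 6 | 3-[2,4-bis(benzyloxy)-6-(4,4,5,5-tetramethyl-1,3,2-dioxaborolan-2-yl)phenyl]-1-[4-(benzyloxy)phenyl]propan-1-one | O=C(CCc1c(B2OC(C)(C)C(C)(C)O2)cc(OCc2ccccc2)cc1OCc1ccccc1)c1ccc(OCc2ccccc2)cc1
F3 | step 6 | 3-[2,4-bis(benzyloxy)-6-hydroxyphenyl]-1-[4-(benzyloxy)phenyl]propan-1-one | O=C(CCc1c(O)cc(OCc2ccccc2)cc1OCc1ccccc1)c1ccc(OCc2ccccc2)cc1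
F4 | step 6 | (1R)-3-[2,4-bis(benzyloxy)-6-hydroxyphenyl]-1-[4-(benzyloxy)phenyl]propan-1-ol | O[C@@H](c1ccc(OCc2ccccc2)cc1)CCc1c(O)cc(OCc2ccccc2)cc1OCc1ccccc1
F0 | step 10 | none | none
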